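The benzofuran is cut into two phenylpropanoids: C2, C3, the formyl carbon and the pendant trioxygenated ring are a cinnamate, whereas O1, C7a, C3a and the benzo ring with its C7 methoxy and C5 hydroxypropyl groups are dihydroconiferyl alcohol. One Ag2O oxidation joins the ester-bearing alkene carbon to the free ortho carbon of that phenol (C3–C3a) and the phenol oxygen to the benzylic carbon (O1–C2), closing the furan ring as its trans-dihydro ester. The precursor is methyl (E)-3-(3-benzyloxy-4-hydroxy-5-methoxyphenyl)acrylate, whose free 4-OH is flanked by two ether groups, used with unprotected dihydroconiferyl alcohol. Dehydrogenation, ester-to-aldehyde adjustment and a single debenzylation finish the route.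

Key step: step 4

Remark: the target has no stereocentre, so 8 and 9 are racemic with one trans enantiomer drawn; the carbon of 5 that forms the C–C bond is the one next to the ester carbonyl (lignan C8, the acrylate α-carbon), and the benzylic carbon (C7) receives the oxygen; 1, 4 and 6 are taken as purchasable.

Step 1
Reactants: 1 3,4-dihydroxy-5-methoxybenzaldehyde
Product: 2 3,4-bis(benzyloxy)-5-methoxybenzaldehyde
Conditions: BnBr (2.4 equiv), K2CO3 (3 equiv), DMF, 60 °C
Reagents that add atoms: benzyl bromide, BrCc1ccccc1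
Why: Williamson etherification, in which excess base and halide carry both the acidic 4-OH and the less acidic 3-OH through to the benzyl ethers.

Step 2
Reactants: 2 3,4-bis(benzyloxy)-5-methoxybenzaldehyde
Product: 3 3-benzyloxy-4-hydroxy-5-methoxybenzaldehyde
Conditions: MgBr2·OEt2 (2 equiv), toluene–Et2O 5:1, 80 °C; 1 M HCl work-up
Reagents that add atoms: none
Why: Chelation-controlled Lewis acid ether cleavage, in which Mg binds the central, out-of-plane 4-O together with a neighbouring ether oxygen, bromide attacks the benzylic CH2 (far faster than a methyl group) and the leaving phenolate is the one para to the aldehyde, so only the flanked 4-O-benzyl group should be lost.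

Step 3
Reactants: 3 3-benzyloxy-4-hydroxy-5-methoxybenzaldehyde; 4 methyl (triphenylphosphoranylidene)acetate (1.3 equiv)
Product: 5 methyl (E)-3-(3-benzyloxy-4-hydroxy-5-methoxyphenyl)acrylate
Conditions: toluene, 90 °C
Reagents that add atoms: none
Why: Wittig olefination with a stabilised ylide, which should give the E-acrylate and needs no added base, so the free phenol is tolerated and the aldehyde is not deactivated as its phenolate.

Step 4
Reactants: 5 methyl (E)-3-(3-benzyloxy-4-hydroxy-5-methoxyphenyl)acrylate; 6 dihydroconiferyl alcohol [4-(3-hydroxypropyl)-2-methoxyphenol] (4 equiv)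
Product: 8 methyl trans-2-(3-benzyloxy-4-hydroxy-5-methoxyphenyl)-5-(3-hydroxypropyl)-7-methoxy-2,3-dihydrobenzofuran-3-carboxylate (racemic), via quinone methide 7 (not isolated)
Conditions: Ag2O (2 equiv), toluene–acetone 2:1, rt, dark, 5 added by syringe pump
Reagents that add atoms: none
Why: Ag2O removes one electron and one proton from each phenol; the phenoxyl radical of 5, with spin at the ester-bearing alkene carbon (C8), combines with the radical of 6 at its only unsubstituted ortho carbon (C5) to form the C3–C3a bond, and tautomerisation of the cyclohexadienone gives quinone methide phenol 7. The phenol oxygen of 7 then adds to the quinone methide carbon in a 5-exo-trig closure that forms the O1–C2 bond and restores the aromatic pendant ring. The closest known reaction type is the Ag2O-mediated oxidative 8–5 dimerisation of ferulate esters to trans-2-aryl-2,3-dihydrobenzofuran-3-carboxylates. The new stereocentres C2 and C3 are set relative to each other by attack of the oxygen on the quinone methide face that places the aryl group anti to the ester (the trans isomer is also the more stable one, and C3 is epimerisable); the product is racemic and both centres vanish in step 6. The step needs cross- over homo-coupling and C–C over C–O coupling: in 5 both positions ortho to the OH carry ether groups, so its radical can bond only through C8 or oxygen, and 6 has a saturated side chain, so C5 is its only unsubstituted carbon with spin density. A fourfold excess of the cheap phenol 6 with slow addition of 5 should hold down the 8–8 dimer of 5, and the aprotic medium disfavours the 8–O–4 pathway, whose quinone methide has no internal nucleophile to trap it.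

Step 5
Reactants: 8 methyl trans-2-(3-benzyloxy-4-hydroxy-5-methoxyphenyl)-5-(3-hydroxypropyl)-7-methoxy-2,3-dihydrobenzofuran-3-carboxylate
Product: 9 methyl trans-2-[3,4-bis(benzyloxy)-5-methoxyphenyl]-5-(3-hydroxypropyl)-7-methoxy-2,3-dihydrobenzofuran-3-carboxylate (racemic)
Conditions: BnBr (1.2 equiv), K2CO3 (2 equiv), acetone, 50 °C
Reagents that add atoms: benzyl bromide, BrCc1ccccc1
Why: Williamson etherification of the only acidic hydroxyl, since K2CO3 deprotonates the phenol but not the primary alcohol; once the phenol is capped the ring can no longer open through a quinone methide, and the new benzyl group leaves later together with the first one.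

Step 6
Reactants: 9 methyl trans-2-[3,4-bis(benzyloxy)-5-methoxyphenyl]-5-(3-hydroxypropyl)-7-methoxy-2,3-dihydrobenzofuran-3-carboxylate
Product: 10 methyl 2-[3,4-bis(benzyloxy)-5-methoxyphenyl]-5-(3-hydroxypropyl)-7-methoxybenzofuran-3-carboxylate
Conditions: DDQ (1.3 equiv), 1,4-dioxane, 90 °C
Reagents that add atoms: none
Why: DDQ dehydrogenation, in which hydride abstraction from C2–H (benzylic to the trioxygenated ring and α to O1) and loss of the acidic C3–H give the aromatic benzofuran and erase both stereocentres, while aryl benzyl ethers and the unactivated primary alcohol are inert to DDQ under anhydrous conditions.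

Step 7
Reactants: 10 methyl 2-[3,4-bis(benzyloxy)-5-methoxyphenyl]-5-(3-hydroxypropyl)-7-methoxybenzofuran-3-carboxylate
Product: 11 3-{2-[3,4-bis(benzyloxy)-5-methoxyphenyl]-3-(hydroxymethyl)-7-methoxybenzofuran-5-yl}propan-1-ol
Conditions: i-Bu2AlH (4 equiv), CH2Cl2, −78 to 0 °C; aq. potassium sodium tartrate work-up
Reagents that add atoms: none
Why: Hydride reduction of the ester to the primary alcohol with excess i-Bu2AlH (one equivalent is consumed by the free hydroxyl), which leaves the benzyl and methyl ethers and the benzofuran untouched.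

Step 8
Reactants: 11 3-{2-[3,4-bis(benzyloxy)-5-methoxyphenyl]-3-(hydroxymethyl)-7-methoxybenzofuran-5-yl}propan-1-ol
Product: 12 2-[3,4-bis(benzyloxy)-5-methoxyphenyl]-5-(3-hydroxypropyl)-7-methoxybenzofuran-3-carbaldehyde
Conditions: activated MnO2 (15 equiv), CH2Cl2, rt
Reagents that add atoms: none
Why: MnO2 oxidation is selective for the activated, benzylic-type benzofuran-3-ylmethanol and should leave the saturated primary alcohol of the side chain alone, so that hydroxyl needs no protecting group.

Step 9
Reactants: 12 2-[3,4-bis(benzyloxy)-5-methoxyphenyl]-5-(3-hydroxypropyl)-7-methoxybenzofuran-3-carbaldehyde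
Product: 13 Mururin C, 2-(3,4-dihydroxy-5-methoxyphenyl)-5-(3-hydroxypropyl)-7-methoxybenzofuran-3-carbaldehyde
Conditions: BCl3 (6 equiv), pentamethylbenzene (8 equiv), CH2Cl2, −78 °C; MeOH quench, aqueous work-up
Reagents that add atoms: none
Why: Lewis acid debenzylation with a cation scavenger, in which BCl3 ionises both aryl benzyl ethers at low temperature and pentamethylbenzene traps the benzyl cations by Friedel–Crafts alkylation, conditions under which aryl methyl ethers, the aldehyde and the benzofuran should persist and the borate esters of the hydroxyl groups are cleaved on quench.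

Compound list
1 | 3,4-dihydroxy-5-methoxybenzaldehyde (5-hydroxyvanillin) | COc1cc(C=O)cc(O)c1O | starting material
2 | 3,4-bis(benzyloxy)-5-methoxybenzaldehyde | COc1cc(C=O)cc(OCc2ccccc2)c1OCc1ccccc1 | intermediate
3 | 3-benzyloxy-4-hydroxy-5-methoxybenzaldehyde | COc1cc(C=O)cc(OCc2ccccc2)c1O | intermediate
4 | methyl (triphenylphosphoranylidene)acetate | COC(=O)C=P(c1ccccc1)(c1ccccc1)c1ccccc1 | starting material
5 | methyl (E)-3-(3-benzyloxy-4-hydroxy-5-methoxyphenyl)acrylate | COC(=O)/C=C/c1cc(OC)c(O)c(OCc2ccccc2)c1 | intermediate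
6 | dihydroconiferyl alcohol, 4-(3-hydroxypropyl)-2-methoxyphenol | COc1cc(CCCO)ccc1O | starting material
7 | methyl 3-(3-benzyloxy-5-methoxy-4-oxocyclohexa-2,5-dien-1-ylidene)-2-[2-hydroxy-5-(3-hydroxypropyl)-3-methoxyphenyl]propanoate (quinone methide, racemic, alkene geometry not defined) | COC(=O)C(C=C1C=C(OC)C(=O)C(OCc2ccccc2)=C1)c1cc(CCCO)cc(OC)c1O | intermediate (not isolated)
8 | methyl trans-2-(3-benzyloxy-4-hydroxy-5-methoxyphenyl)-5-(3-hydroxypropyl)-7-methoxy-2,3-dihydrobenzofuran-3-carboxylate (racemic, one enantiomer drawn) | COC(=O)[C@@H]1[C@@H](c2cc(OC)c(O)c(OCc3ccccc3)c2)Oc2c(OC)cc(CCCO)cc21 | intermediate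
9 | methyl trans-2-[3,4-bis(benzyloxy)-5-methoxyphenyl]-5-(3-hydroxypropyl)-7-methoxy-2,3-dihydrobenzofuran-3-carboxylate (racemic, one enantiomer drawn) | COC(=O)[C@@H]1[C@@H](c2cc(OC)c(OCc3ccccc3)c(OCc3ccccc3)c2)Oc2c(OC)cc(CCCO)cc21 | intermediate
10 | methyl 2-[3,4-bis(benzyloxy)-5-methoxyphenyl]-5-(3-hydroxypropyl)-7-methoxybenzofuran-3-carboxylate | COC(=O)c1c(-c2cc(OC)c(OCc3ccccc3)c(OCc3ccccc3)c2)oc2c(OC)cc(CCCO)cc12 | intermediate
11 | 3-{2-[3,4-bis(benzyloxy)-5-methoxyphenyl]-3-(hydroxymethyl)-7-methoxybenzofuran-5-yl}propan-1-ol | OCc1c(-c2cc(OC)c(OCc3ccccc3)c(OCc3ccccc3)c2)oc2c(OC)cc(CCCO)cc12 | intermediate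
12 | 2-[3,4-bis(benzyloxy)-5-methoxyphenyl]-5-(3-hydroxypropyl)-7-methoxybenzofuran-3-carbaldehyde | O=Cc1c(-c2cc(OC)c(OCc3ccccc3)c(OCc3ccccc3)c2)oc2c(OC)cc(CCCO)cc12 | intermediate
13 | Mururin C, 2-(3,4-dihydroxy-5-methoxyphenyl)-5-(3-hydroxypropyl)-7-methoxybenzofuran-3-carbaldehyde | COc1cc(-c2oc3c(OC)cc(CCCO)cc3c2C=O)cc(O)c1O | target

Total step count: 9 steps.
Longest linear sequence: 9 steps (1 to 13); 4 and 6 enter as purchased materials.

Steps most likely to fail

Step 4 (oxidative cross-coupling). Homo-coupling of each phenol may outrun the cross-coupling, bonding may go through oxygen instead of carbon, and the product phenol may be oxidised further. The fallback builds the same benzofuran ester without radical chemistry. It sets out from 6 and 2 and comes back at 10, bypassing 8, 9 and step 6.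
- Iodination of 6 ortho to the phenol (N-iodosuccinimide, cat. TsOH, MeCN) should give 4-(3-hydroxypropyl)-2-iodo-6-methoxyphenol F1.
- Aldehyde 2 is homologated with dimethyl (1-diazo-2-oxopropyl)phosphonate, K2CO3 and MeOH (Seyferth–Gilbert reaction, Ohira–Bestmann variant) to 1,2-bis(benzyloxy)-5-ethynyl-3-methoxybenzene F2.
- Sonogashira coupling of the two (PdCl2(PPh3)2, CuI, Et3N, THF, rt) should give 2-{[3,4-bis(benzyloxy)-5-methoxyphenyl]ethynyl}-4-(3-hydroxypropyl)-6-methoxyphenol F3.
- Carbonylative oxypalladation–cyclisation catalysed by divalent palladium (PdI2, thiourea, CBr4, Cs2CO3, CO, MeOH) converts this o-alkynylphenol into ester 10.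

Step 6 (DDQ dehydrogenation). Hydride abstraction at the side-chain benzylic CH2 (para to O1) or oxidative loss of a benzyl ether may compete with dehydrogenation of the ring. The fallback introduces the double bond by enolate chemistry. It sets out from 9 and comes back at 10.
- Silylation (t-BuMe2SiCl, imidazole, DMF) gives methyl trans-2-[3,4-bis(benzyloxy)-5-methoxyphenyl]-5-[3-(tert-butyldimethylsilyloxy)propyl]-7-methoxy-2,3-dihydrobenzofuran-3-carboxylate F4.
- Deprotonation with LiN(i-Pr)2 in THF at −78 °C and trapping with PhSeBr should give methyl 2-[3,4-bis(benzyloxy)-5-methoxyphenyl]-5-[3-(tert-butyldimethylsilyloxy)propyl]-7-methoxy-3-(phenylselanyl)-2,3-dihydrobenzofuran-3-carboxylate F5. Selenium enters anti to the C2 aryl group and is therefore syn to C2–H.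
- Oxidation with H2O2 (CH2Cl2, 0 °C to rt) and selenoxide syn-elimination give methyl 2-[3,4-bis(benzyloxy)-5-methoxyphenyl]-5-[3-(tert-butyldimethylsilyloxy)propyl]-7-methoxybenzofuran-3-carboxylate F6.
- Bu4NF in THF returns 10.

Step 9 (double debenzylation). The second benzyl group may be removed incompletely, the methyl ether next to the boron-bound catechol may be cleaved with chelation assistance, or the Lewis acid may attack the aldehyde. The fallback changes the protecting groups before the aldehyde exists. It sets out from 10 and comes back at 13.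
- Hydrogenolysis (H2, 10% Pd/C, EtOAc, rt) gives methyl 2-(3,4-dihydroxy-5-methoxyphenyl)-5-(3-hydroxypropyl)-7-methoxybenzofuran-3-carboxylate F7.
- Silylation of all three hydroxyls (t-BuMe2SiCl, imidazole, DMF) gives methyl 2-[3,4-bis(tert-butyldimethylsilyloxy)-5-methoxyphenyl]-5-[3-(tert-butyldimethylsilyloxy)propyl]-7-methoxybenzofuran-3-carboxylate F8.
- Reduction with i-Bu2AlH (CH2Cl2, −78 to 0 °C) gives {2-[3,4-bis(tert-butyldimethylsilyloxy)-5-methoxyphenyl]-5-[3-(tert-butyldimethylsilyloxy)propyl]-7-methoxybenzofuran-3-yl}methanol F9.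
- MnO2 in CH2Cl2 gives 2-[3,4-bis(tert-butyldimethylsilyloxy)-5-methoxyphenyl]-5-[3-(tert-butyldimethylsilyloxy)propyl]-7-methoxybenzofuran-3-carbaldehyde F10.
- HF·pyridine in THF at 0 °C removes the three silyl groups to give 13.

Further compounds
F1 | step 4 | 4-(3-hydroxypropyl)-2-iodo-6-methoxyphenol | COc1cc(CCCO)cc(I)c1O
F2 | step 4 | 1,2-bis(benzyloxy)-5-ethynyl-3-methoxybenzene | C#Cc1cc(OC)c(OCc2ccccc2)c(OCc2ccccc2)c1
F3 | step 4 | 2-{[3,4-bis(benzyloxy)-5-methoxyphenyl]ethynyl}-4-(3-hydroxypropyl)-6-methoxyphenol | COc1cc(CCCO)cc(C#Cc2cc(OC)c(OCc3ccccc3)c(OCc3ccccc3)c2)c1O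
F4 | step 6 | methyl trans-2-[3,4-bis(benzyloxy)-5-methoxyphenyl]-5-[3-(tert-butyldimethylsilyloxy)propyl]-7-methoxy-2,3-dihydrobenzofuran-3-carboxylate (racemic) | COC(=O)[C@@H]1[C@@H](c2cc(OC)c(OCc3ccccc3)c(OCc3ccccc3)c2)Oc2c(OC)cc(CCCO[Si](C)(C)C(C)(C)C)cc21
F5 | step 6 | methyl 2-[3,4-bis(benzyloxy)-5-methoxyphenyl]-5-[3-(tert-butyldimethylsilyloxy)propyl]-7-methoxy-3-(phenylselanyl)-2,3-dihydrobenzofuran-3-carboxylate (racemic, PhSe trans to the C2 aryl group) | COC(=O)[C@@]1([Se]c3ccccc3)[C@@H](c3cc(OC)c(OCc4ccccc4)c(OCc4ccccc4)c3)Oc2c(OC)cc(CCCO[Si](C)(C)C(C)(C)C)cc21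
F6 | step 6 | methyl 2-[3,4-bis(benzyloxy)-5-methoxyphenyl]-5-[3-(tert-butyldimethylsilyloxy)propyl]-7-methoxybenzofuran-3-carboxylate | COC(=O)c1c(-c2cc(OC)c(OCc3ccccc3)c(OCc3ccccc3)c2)oc2c(OC)cc(CCCO[Si](C)(C)C(C)(C)C)cc12
F7 | step 9 | methyl 2-(3,4-dihydroxy-5-methoxyphenyl)-5-(3-hydroxypropyl)-7-methoxybenzofuran-3-carboxylate | COC(=O)c1c(-c2cc(OC)c(O)c(O)c2)oc2c(OC)cc(CCCO)cc12
F8 | step 9 | methyl 2-[3,4-bis(tert-butyldimethylsilyloxy)-5-methoxyphenyl]-5-[3-(tert-butyldimethylsilyloxy)propyl]-7-methoxybenzofuran-3-carboxylate | COC(=O)c1c(-c2cc(OC)c(O[Si](C)(C)C(C)(C)C)c(O[Si](C)(C)C(C)(C)C)c2)oc2c(OC)cc(CCCO[Si](C)(C)C(C)(C)C)cc12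
F9 | step 9 | {2-[3,4-bis(tert-butyldimethylsilyloxy)-5-methoxyphenyl]-5-[3-(tert-butyldimethylsilyloxy)propyl]-7-methoxybenzofuran-3-yl}methanol | OCc1c(-c2cc(OC)c(O[Si](C)(C)C(C)(C)C)c(O[Si](C)(C)C(C)(C)C)c2)oc2c(OC)cc(CCCO[Si](C)(C)C(C)(C)C)cc12
F10 | step 9 | 2-[3,4-bis(tert-butyldimethylsilyloxy)-5-methoxyphenyl]-5-[3-(tert-butyldimethylsilyloxy)propyl]-7-methoxybenzofuran-3-carbaldehyde | O=Cc1c(-c2cc(OC)c(O[Si](C)(C)C(C)(C)C)c(O[Si](C)(C)C(C)(C)C)c2)oc2c(OC)cc(CCCO[Si](C)(C)C(C)(C)C)cc12
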